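Retrosynthesis: the three angelate C–O bonds and the C1 ketone (carried as an exocyclic CH2) come off first, and the 7,8,9-triol goes back to a C8=C9 enone. Then the C5–C6 bond of the seven-membered ring (cyclobutane CH to the gem-dimethyl carbon) is cut as an aldol bond, the cyclobutane bonds C4–C5 and C10–C11 as a ketene–alkene [2+2], and the open chain at C4=C10 (Claisen) and C2–C3 (enolate alkylation).
Forward: acyclic C16 keto-dienoic acid → cyclobutane and six-membered ring together (vinylketene [2+2], bicyclo[3.1.1]heptan-6-one) → seven-membered ring by reductive aldol closure of C5–C6 → removal of the C5 oxygen → enone, C1 ketone, triol, esters.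
Enabling feature: the cyclobutanone carbon C5 is flanked by the bridgehead CH groups C4 and C11 (no enolization, no elimination), is strain-activated, and lies about 2.1 Å across the four-membered ring from C10, whose C9–C8–C7–C6 chain hangs on the same face. A fully substituted C6 enolate can therefore only add to C5, closing the bicyclo[4.1.1]octane and creating the gem-dimethyl carbon.
Stereochemistry: C3 from an oxazolidinone alkylation; it is relayed by A(1,3) strain to C4, C10 and C11 in the [2+2] (E-alkene geometry puts the C10 methyl syn to the C1–C3 bridge); C5 is dictated by the cage; C7 by CBS reduction; C8 and C9 by osmylation anti to the C7 hydroxyl.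

Key step: step 11

Numbering used for all bicyclic and tricyclic compounds: C1 ring-ketone carbon, C2, C3 (methyl-bearing), cyclobutane C4–C5–C11–C10 (C4 next to C3, C11 next to C1, C10 methyl-bearing), C6 gem-dimethyl carbon, C7–C9 oxygenated carbons; angeloyl = (Z)-2-methylbut-2-enoyl.
Assumption: the two faces of the seven-membered ring are nearly equivalent (pseudo-mirror plane through C2, C5 and C10), so C7 has to be set by reagent control; tert-butyl 3-methylbut-2-enoate and angelic anhydride are taken as purchasable.

Step 1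
Reactants: 1 tert-butyl 3-methylbut-2-enoate
Product: 2 tert-butyl (2E)-4-bromo-3-methylbut-2-enoate
Conditions: NBS, AIBN (cat.), PhCF3, 80 °C; (2E) isomer separated from (2Z) by chromatography
Reagents that add atoms: N-bromosuccinimide, O=C1CCC(=O)N1Br
Why: Wohl–Ziegler allylic bromination of a 3-methylbut-2-enoate is the standard route to 4-bromo-3-methylbut-2-enoates; the (2E) isomer is kept because it leaves the methyl group cis to the carbonyl, the one that is deprotonated when the vinylketene is generated in step 10.

Step 2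
Reactants: 3 (4S)-4-benzyl-3-propanoyl-1,3-oxazolidin-2-one; 2 tert-butyl (2E)-4-bromo-3-methylbut-2-enoate
Product: 4 (4S)-4-benzyl-3-[(2R,4E)-6-tert-butoxy-2,4-dimethyl-6-oxohex-4-enoyl]-1,3-oxazolidin-2-one
Conditions: NaN(SiMe3)2, THF, −78 °C; then 2, −78 → −30 °C
Reagents that add atoms: none
Why: Evans asymmetric alkylation: the chelated Z-sodium enolate is alkylated (SN2) on the face opposite the benzyl group, which should give the (2R) centre (future C3), and the β,β-disubstituted enoate resists competing conjugate addition.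

Step 3
Reactants: 4 (4S)-4-benzyl-3-[(2R,4E)-6-tert-butoxy-2,4-dimethyl-6-oxohex-4-enoyl]-1,3-oxazolidin-2-one
Product: 5 tert-butyl (2E,5R)-6-hydroxy-3,5-dimethylhex-2-enoate
Conditions: LiBH4, MeOH (1 equiv), Et2O, 0 °C
Reagents that add atoms: none
Why: Reductive cleavage of the N-acyl oxazolidinone with LiBH4 is faster than reduction of the hindered conjugated tert-butyl ester and leaves the new stereocentre untouched while releasing the auxiliary.

Step 4
Reactants: 5 tert-butyl (2E,5R)-6-hydroxy-3,5-dimethylhex-2-enoate
Product: 6 tert-butyl (2E,5R)-3,5-dimethyl-6-oxohex-2-enoate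
Conditions: Dess–Martin periodinane, NaHCO3, CH2Cl2, 0 °C → rt
Reagents that add atoms: none
Why: Dess–Martin oxidation under buffered conditions should give the α-methyl aldehyde without epimerization.

Step 5
Reactants: 6 tert-butyl (2E,5R)-3,5-dimethyl-6-oxohex-2-enoate
Product: 7 tert-butyl (2E,5R)-6-hydroxy-3,5,7-trimethylocta-2,7-dienoate (both C6 epimers)
Conditions: CH2=C(CH3)MgBr, THF, −78 °C
Reagents that add atoms: isopropenylmagnesium bromide, CC(=C)[Mg]Br
Why: Grignard 1,2-addition to the aldehyde at low temperature spares the tert-butyl enoate; the new carbinol centre forms as a mixture that does not matter because it is destroyed in step 6.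

Step 6
Reactants: 7 tert-butyl (2E,5R)-6-hydroxy-3,5,7-trimethylocta-2,7-dienoate
Product: 9 ethyl tert-butyl (2E,5R,6E)-3,5,7-trimethyldeca-2,6-dienedioate (C1 tert-butyl ester; C10 ethyl ester), via ketene acetal 8 (not isolated)
Conditions: MeC(OEt)3, EtCO2H (cat.), 140 °C, EtOH distilled off
Reagents that add atoms: triethyl orthoacetate, CC(OCC)(OCC)OCC
Why: Johnson–Claisen orthoester rearrangement: the [3,3] shift of the ketene acetal through a chair with the C5 substituent equatorial should give the (6E) trisubstituted alkene and the two-carbon ester arm without touching the C5 stereocentre.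

Step 7
Reactants: 9 ethyl tert-butyl (2E,5R,6E)-3,5,7-trimethyldeca-2,6-dienedioate
Product: 10 tert-butyl (2E,5R,6E)-10-[methoxy(methyl)amino]-3,5,7-trimethyl-10-oxodeca-2,6-dienoate
Conditions: Me(MeO)NH·HCl, i-PrMgCl, THF, −20 °C
Reagents that add atoms: N,O-dimethylhydroxylamine hydrochloride, CNOC.Cl
Why: Weinreb amide formation by aminolysis of the saturated ethyl ester with the magnesium amide made in situ; the conjugated tert-butyl ester is too hindered and too weakly electrophilic to react.

Step 8
Reactants: 10 tert-butyl (2E,5R,6E)-10-[methoxy(methyl)amino]-3,5,7-trimethyl-10-oxodeca-2,6-dienoate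
Product: 11 tert-butyl (2E,5R,6E)-3,5,7,11-tetramethyl-10-oxododeca-2,6,11-trienoate
Conditions: CH2=C(CH3)MgBr, THF, −20 → 0 °C; inverse quench into cold aq. KHSO4
Reagents that add atoms: isopropenylmagnesium bromide, CC(=C)[Mg]Br
Why: Weinreb ketone synthesis: the chelated tetrahedral adduct prevents over-addition and the acidic inverse quench keeps the liberated amine from adding to the new isopropenyl ketone, whose CH2 terminus is the hydride acceptor of step 11.

Step 9
Reactants: 11 tert-butyl (2E,5R,6E)-3,5,7,11-tetramethyl-10-oxododeca-2,6,11-trienoate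
Product: 12 (2E,5R,6E)-3,5,7,11-tetramethyl-10-oxododeca-2,6,11-trienoic acid
Conditions: ZnBr2, CH2Cl2, rt
Reagents that add atoms: none
Why: Lewis acid cleavage of the tert-butyl ester (loss of 2-methylpropene) frees the acid without base, which the enone would not tolerate, and without strong protic acid, which the trisubstituted alkene would not tolerate.

Step 10
Reactants: 12 (2E,5R,6E)-3,5,7,11-tetramethyl-10-oxododeca-2,6,11-trienoic acid
Product: 15 bicyclic cycloadduct (4R)-4,7-dimethyl-2-methylidene-7-(4-methyl-3-oxopent-4-en-1-yl)bicyclo[3.1.1]heptan-6-one (4-methyl anti to C7; side chain anti to the C2–C4 bridge), via acid chloride 13 (not isolated), via vinylketene 14 (not isolated)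
Conditions: (COCl)2, benzene, rt; concentrate; then slow addition (6 h) to Et3N, toluene, reflux, high dilution, exclusion of light
Reagents that add atoms: none
Why: Intramolecular [2+2] cycloaddition of a vinylketene (made by γ-deprotonation of the 3-methyl-2-enoyl chloride) with a trisubstituted alkene three atoms away is a known route to bicyclo[3.1.1]heptan-6-ones: the ketene carbonyl carbon bonds to the CH alkene carbon (future C4) and the ketene α-carbon to the methyl-bearing carbon (future C10), the suprafacial addition to the E alkene puts the C10 methyl syn to the three-carbon bridge, and A(1,3) strain between that methyl and the C3 centre (C3–H in the alkene plane, C3 methyl turned away) selects the alkene face so that C4, C10 and C11 are set from C3.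

Step 11
Reactants: 15 (4R)-4,7-dimethyl-2-methylidene-7-(4-methyl-3-oxopent-4-en-1-yl)bicyclo[3.1.1]heptan-6-one
Product: 17 (3R)-5-hydroxy-1-methylidenelongipinan-7-one (tertiary cyclobutanol; hydroxyl syn to the C1–C3 bridge), via copper enolate 16 (not isolated)
Conditions: [(Ph3P)CuH]6 (0.4 equiv of hexamer), toluene/THF, −40 → 0 °C; aq. NH4Cl
Reagents that add atoms: none
Why: Hydride from [(Ph3P)CuH]6 adds conjugatively to the CH2 terminus of the isopropenyl ketone, so C6 becomes a fully substituted copper enolate carbon carrying both methyl groups, and this enolate adds to the strained cyclobutanone carbonyl C5 in an intramolecular aldol reaction that forms the C5–C6 bond. The closest known reaction type is the copper hydride-mediated reductive aldol cyclization of keto enones. The seven-membered ring (C5–C6–C7–C8–C9–C10–C11, a bicyclo[4.1.1]octane across the cyclobutane) closes in a 7-(enolendo)-exo-trig mode. The new stereocentre C5 is set by the cage: the chain hangs from C10 on the face anti to the C1–C3 bridge and can reach C5 only from that face, so the hydroxyl is forced syn to the bridge, and C6 is not stereogenic. Chemoselectivity (1,4-reduction of the enone before 1,2-reduction of the cyclobutanone) rests on the soft copper hydride, regioselectivity on the site of hydride delivery (no C8 enolate, hence no five-membered closure), and the cyclobutanone cannot quench the enolate by proton transfer because both its α-carbons (C4, C11) are bridgeheads.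

Step 12
Reactants: 17 (3R)-5-hydroxy-1-methylidenelongipinan-7-one
Product: 18 (3R)-5-[(methoxyoxalyl)oxy]-1-methylidenelongipinan-7-one
Conditions: ClC(O)CO2Me, DMAP, pyridine, CH2Cl2, 0 °C → rt
Reagents that add atoms: methyl chlorooxoacetate, COC(=O)C(Cl)=O
Why: Acylation of the tertiary cyclobutanol as its methyl oxalate, the small and very electrophilic acyl chloride being the usual answer to hindered tertiary alcohols; amine bases avoid the free alkoxide, which could undergo retro-aldol or ring-opening fragmentation.

Step 13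
Reactants: 18 (3R)-5-[(methoxyoxalyl)oxy]-1-methylidenelongipinan-7-one
Product: 19 (3R)-1-methylidenelongipinan-7-one
Conditions: Bu3SnH (5 equiv, 0.5 M), AIBN, toluene, 110 °C
Reagents that add atoms: none
Why: Barton–McCombie-type radical deoxygenation of a tertiary methyl oxalate: elimination is impossible (C4 and C11 are bridgeheads, C6 is quaternary), the C5 radical can accept hydrogen only in the position left by the cage, and the high Bu3SnH concentration is meant to outrun opening of the cyclobutyl radical.

Step 14
Reactants: 19 (3R)-1-methylidenelongipinan-7-one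
Product: 20 (3R)-1-methylidenelongipin-8-en-7-one
Conditions: 2-iodoxybenzoic acid (IBX), DMSO/toluene, 75 °C
Reagents that add atoms: none
Why: IBX dehydrogenation of a ketone to the enone; C7 can enolize only toward C8 because C6 is quaternary, and C10 is quaternary, so only the C8=C9 enone can form and over-oxidation to a dienone is impossible.

Step 15
Reactants: 20 (3R)-1-methylidenelongipin-8-en-7-one
Product: 22 (3R)-longipin-8-ene-1,7-dione, via diol 21 (not isolated)
Conditions: OsO4 (2 mol %), NaIO4, 2,6-lutidine, 1,4-dioxane/H2O, rt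
Reagents that add atoms: OsO4 (catalytic oxygen carrier), O=[Os](=O)(=O)=O; sodium periodate, [Na+].[O-]I(=O)(=O)=O
Why: Lemieux–Johnson oxidative cleavage: OsO4 dihydroxylates the electron-rich 1,1-disubstituted methylidene much faster than the hindered electron-poor enone alkene and NaIO4 cleaves the diol to the C1 ketone.

Step 16
Reactants: 22 (3R)-longipin-8-ene-1,7-dione
Product: 23 (3R)-longipin-8-ene-1,7-dione 1-(ethane-1,2-diyl ketal)
Conditions: (TMSOCH2)2, TMSOTf (cat.), CH2Cl2, −78 → −20 °C
Reagents that add atoms: 1,2-bis(trimethylsilyloxy)ethane, C[Si](C)(C)OCCO[Si](C)(C)C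
Why: Ketalization with the bis-silyl ether of ethylene glycol under TMSOTf catalysis is selective for the saturated C1 ketone over the conjugated ketone flanked by a quaternary carbon; it masks C1 so that C7 is the only carbonyl in step 17.

Step 17
Reactants: 23 (3R)-longipin-8-ene-1,7-dione 1-(ethane-1,2-diyl ketal)
Product: 24 (3R,7R)-7-hydroxylongipin-8-en-1-one ethane-1,2-diyl ketal (hydroxyl syn to C4)
Conditions: (S)-2-methyl-CBS-oxazaborolidine (0.5 equiv), BH3·SMe2, toluene, −40 °C
Reagents that add atoms: none
Why: Corey–Bakshi–Shibata reduction: the ring itself offers no facial bias at C7, so the catalyst decides, and with the quaternary C6 as the large group and the alkenyl C8 as the small group the (S)-catalyst should deliver hydride to give the (7R) allylic alcohol with the hydroxyl syn to C4.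

Step 18
Reactants: 24 (3R,7R)-7-hydroxylongipin-8-en-1-one ethane-1,2-diyl ketal
Product: 25 (3R)-7,8,9-trihydroxylongipinan-1-one ethane-1,2-diyl ketal (7-OH syn to C4; 8-OH/9-OH syn to C11)
Conditions: OsO4 (5 mol %), NMO, acetone/H2O, rt
Reagents that add atoms: OsO4 (catalytic oxygen carrier), O=[Os](=O)(=O)=O; N-methylmorpholine N-oxide, C[N+]1([O-])CCOCC1
Why: Catalytic OsO4/NMO dihydroxylation: syn addition gives the cis C8/C9 diol, and attack anti to the allylic C7 hydroxyl (the usual sense for cyclic allylic alcohols) should give the 7,8-trans-8,9-cis triol.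

Step 19
Reactants: 25 (3R)-7,8,9-trihydroxylongipinan-1-one ethane-1,2-diyl ketal
Product: 26 (3R)-7,8,9-tris(angeloyloxy)longipinan-1-one ethane-1,2-diyl ketal
Conditions: LiN(SiMe3)2 (3.3 equiv), THF, −78 °C; angelic anhydride (4.5 equiv), −78 → 0 °C
Reagents that add atoms: angelic anhydride, C/C=C(/C)C(=O)OC(=O)/C(C)=C\C
Why: Acylation of the lithium alkoxides with the anhydride (no nucleophilic catalyst, no acid chloride) is the method of choice for angelates because it avoids Z to E isomerization; all three hydroxyls get the same acyl group, so acyl migration is harmless.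

Step 20
Reactants: 26 (3R)-7,8,9-tris(angeloyloxy)longipinan-1-one ethane-1,2-diyl ketal
Product: 27 (3R)-7,8,9-tris(angeloyloxy)longipinan-1-one (7-ester syn to C4; 8- and 9-esters syn to C11; CNP0138097.1)
Conditions: PPTS, acetone/H2O, 55 °C
Reagents that add atoms: water, O
Why: Acid-catalysed hydrolysis of the dioxolane under mild conditions should unmask the C1 ketone without hydrolysing or isomerizing the angelates.

Compound list
1 | tert-butyl 3-methylbut-2-enoate | CC(C)=CC(=O)OC(C)(C)C | starting material
2 | tert-butyl (2E)-4-bromo-3-methylbut-2-enoate | BrC/C(C)=C/C(=O)OC(C)(C)C | intermediate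
3 | (4S)-4-benzyl-3-propanoyl-1,3-oxazolidin-2-one | CCC(=O)N1[C@@H](Cc2ccccc2)COC1=O | starting material
4 | (4S)-4-benzyl-3-[(2R,4E)-6-tert-butoxy-2,4-dimethyl-6-oxohex-4-enoyl]-1,3-oxazolidin-2-one | CC(C)(C)OC(=O)/C=C(\C)C[C@@H](C)C(=O)N1[C@@H](Cc2ccccc2)COC1=O | intermediate
5 | tert-butyl (2E,5R)-6-hydroxy-3,5-dimethylhex-2-enoate | CC(C)(C)OC(=O)/C=C(\C)C[C@@H](C)CO | intermediate
6 | tert-butyl (2E,5R)-3,5-dimethyl-6-oxohex-2-enoate | CC(C)(C)OC(=O)/C=C(\C)C[C@@H](C)C=O | intermediate
7 | tert-butyl (2E,5R)-6-hydroxy-3,5,7-trimethylocta-2,7-dienoate (C6 epimers, centre left open) | CC(C)(C)OC(=O)/C=C(\C)C[C@@H](C)C(O)C(C)=C | intermediate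
8 | ketene acetal, tert-butyl (2E,5R)-6-[(1-ethoxyethenyl)oxy]-3,5,7-trimethylocta-2,7-dienoate (not isolated) | CC(C)(C)OC(=O)/C=C(\C)C[C@@H](C)C(OC(=C)OCC)C(C)=C | intermediate
9 | ethyl tert-butyl (2E,5R,6E)-3,5,7-trimethyldeca-2,6-dienedioate (C1 tert-butyl, C10 ethyl) | CC(C)(C)OC(=O)/C=C(\C)C[C@@H](C)/C=C(\C)CCC(=O)OCC | intermediate
10 | tert-butyl (2E,5R,6E)-10-[methoxy(methyl)amino]-3,5,7-trimethyl-10-oxodeca-2,6-dienoate | CC(C)(C)OC(=O)/C=C(\C)C[C@@H](C)/C=C(\C)CCC(=O)N(C)OC | intermediate
11 | tert-butyl (2E,5R,6E)-3,5,7,11-tetramethyl-10-oxododeca-2,6,11-trienoate | CC(C)(C)OC(=O)/C=C(\C)C[C@@H](C)/C=C(\C)CCC(=O)C(C)=C | intermediate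
12 | (2E,5R,6E)-3,5,7,11-tetramethyl-10-oxododeca-2,6,11-trienoic acid | OC(=O)/C=C(\C)C[C@@H](C)/C=C(\C)CCC(=O)C(C)=C | intermediate
13 | acid chloride, (2E,5R,6E)-3,5,7,11-tetramethyl-10-oxododeca-2,6,11-trienoyl chloride (not isolated) | ClC(=O)/C=C(\C)C[C@@H](C)/C=C(\C)CCC(=O)C(C)=C | intermediate
14 | vinylketene, (5R,6E)-5,7,11-trimethyl-3-methylidenedodeca-1,6,11-triene-1,10-dione (not isolated) | O=C=CC(=C)C[C@@H](C)/C=C(\C)CCC(=O)C(C)=C | intermediate
15 | (4R)-4,7-dimethyl-2-methylidene-7-(4-methyl-3-oxopent-4-en-1-yl)bicyclo[3.1.1]heptan-6-one (4-methyl anti to C7; side chain anti to the C2–C4 bridge) | C=C1C[C@@H](C)[C@H]2C(=O)[C@@H]1[C@]2(C)CCC(=O)C(C)=C | intermediate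
16 | copper enolate of the 4-methyl-3-oxopentyl ketone derived from 15 (monovalent copper, Ph3P ligands omitted; not isolated) | C=C1C[C@@H](C)[C@H]2C(=O)[C@@H]1[C@]2(C)CCC(O[Cu])=C(C)C | intermediate
17 | (3R)-5-hydroxy-1-methylidenelongipinan-7-one (hydroxyl syn to the C1–C3 bridge) | C=C1C[C@@H](C)[C@H]2[C@]3(O)C(C)(C)C(=O)CC[C@@]2(C)[C@H]13 | intermediate
18 | (3R)-5-[(methoxyoxalyl)oxy]-1-methylidenelongipinan-7-one | C=C1C[C@@H](C)[C@H]2[C@]3(OC(=O)C(=O)OC)C(C)(C)C(=O)CC[C@@]2(C)[C@H]13 | intermediate
19 | (3R)-1-methylidenelongipinan-7-one | C=C1C[C@@H](C)[C@H]2[C@@H]3C(C)(C)C(=O)CC[C@@]2(C)[C@H]13 | intermediate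
20 | (3R)-1-methylidenelongipin-8-en-7-one | C=C1C[C@@H](C)[C@H]2[C@@H]3C(C)(C)C(=O)C=C[C@@]2(C)[C@H]13 | intermediate
21 | diol, (3R)-1-hydroxy-1-(hydroxymethyl)longipin-8-en-7-one (predominant C1 epimer drawn; not isolated) | OC[C@]1(O)C[C@@H](C)[C@H]2[C@@H]3C(C)(C)C(=O)C=C[C@@]2(C)[C@H]13 | intermediate
22 | (3R)-longipin-8-ene-1,7-dione | O=C1C[C@@H](C)[C@H]2[C@@H]3C(C)(C)C(=O)C=C[C@@]2(C)[C@H]13 | intermediate
23 | (3R)-longipin-8-ene-1,7-dione 1-(ethane-1,2-diyl ketal) | O1CCOC12C[C@@H](C)[C@H]3[C@@H]4C(C)(C)C(=O)C=C[C@@]3(C)[C@H]24 | intermediate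
24 | (3R,7R)-7-hydroxylongipin-8-en-1-one ethane-1,2-diyl ketal (hydroxyl syn to C4) | O1CCOC12C[C@@H](C)[C@H]3[C@@H]4C(C)(C)[C@H](O)C=C[C@@]3(C)[C@H]24 | intermediate
25 | (3R)-7,8,9-trihydroxylongipinan-1-one ethane-1,2-diyl ketal (7-OH syn to C4; 8-OH and 9-OH syn to C11) | O1CCOC12C[C@@H](C)[C@H]3[C@@H]4C(C)(C)[C@H](O)[C@@H](O)[C@@H](O)[C@@]3(C)[C@H]24 | intermediate
26 | (3R)-7,8,9-tris(angeloyloxy)longipinan-1-one ethane-1,2-diyl ketal | O1CCOC12C[C@@H](C)[C@H]3[C@@H]4C(C)(C)[C@H](OC(=O)/C(C)=C\C)[C@@H](OC(=O)/C(C)=C\C)[C@@H](OC(=O)/C(C)=C\C)[C@@]3(C)[C@H]24 | intermediate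
27 | (3R)-7,8,9-tris(angeloyloxy)longipinan-1-one, CNP0138097.1 | O=C1C[C@@H](C)[C@H]2[C@@H]3C(C)(C)[C@H](OC(=O)/C(C)=C\C)[C@@H](OC(=O)/C(C)=C\C)[C@@H](OC(=O)/C(C)=C\C)[C@@]2(C)[C@H]13 | target

Total steps: 20. Longest linear sequence: 20 steps (1 → 27; compound 3 enters at step 2).

Steps most likely to fail

Step 11. The tetrasubstituted copper enolate may be protonated on work-up before the slow seven-membered closure, or the aldolate may revert by retro-aldol or homoallylic ring opening of the cyclobutanol. The fallback sets out from 15 and returns at 17. 1,4-Hydrosilylation of the enone with Et3SiH and (Ph3P)3RhCl should give the regiodefined triethylsilyl enol ether F1. This is then closed onto C5 in a separate Mukaiyama aldol step with TiCl4 in CH2Cl2 at −78 °C, and aqueous work-up should give 17.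

Step 13. Opening of the cyclobutyl radical at C5 (β-scission toward a tertiary radical and a diene) may compete with hydrogen transfer at 110 °C. The fallback sets out from 18 and returns at 19. Selective saponification of the methyl ester of 18 with CsOH in THF/H2O should give the caesium oxalate F2. This is decarboxylated at room temperature under blue light with Ir[dF(CF3)ppy]2(dtbbpy)PF6 in the presence of a thiol hydrogen-atom donor, so that the radical is formed cold and is trapped by a much faster donor.

Step 19. Acylation of the two neopentyl hydroxyls (C7, C9) may stay incomplete, and the angeloyl groups may isomerize from Z to E under forcing conditions. The fallback sets out from 25 and returns at 26. Esterification with 2-[bis(2,2,2-trifluoroethoxy)phosphoryl]propanoic acid (DIC, DMAP, CH2Cl2) should give the tris(phosphonopropanoate) F3. A threefold Still–Gennari olefination with acetaldehyde (KN(SiMe3)2, 18-crown-6, THF, −78 °C) then builds the three (Z)-2-methylbut-2-enoates in place.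

Further compounds
F1 | step 11 | (4R)-4,7-dimethyl-2-methylidene-7-[4-methyl-3-(triethylsilyloxy)pent-3-en-1-yl]bicyclo[3.1.1]heptan-6-one | C=C1C[C@@H](C)[C@H]2C(=O)[C@@H]1[C@]2(C)CCC(O[Si](CC)(CC)CC)=C(C)C
F2 | step 13 | caesium salt of the C5 hydrogen oxalate of 17 | C=C1C[C@@H](C)[C@H]2[C@]3(OC(=O)C(=O)[O-])C(C)(C)C(=O)CC[C@@]2(C)[C@H]13.[Cs+]
F3 | step 19 | (3R)-7,8,9-tris{2-[bis(2,2,2-trifluoroethoxy)phosphoryl]propanoyloxy}longipinan-1-one ethane-1,2-diyl ketal (propanoate α-centres left open) | O1CCOC12C[C@@H](C)[C@H]3[C@@H]4C(C)(C)[C@H](OC(=O)C(C)P(=O)(OCC(F)(F)F)OCC(F)(F)F)[C@@H](OC(=O)C(C)P(=O)(OCC(F)(F)F)OCC(F)(F)F)[C@@H](OC(=O)C(C)P(=O)(OCC(F)(F)F)OCC(F)(F)F)[C@@]3(C)[C@H]24
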